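**Structural features**

The target is a single 36-membered macrolactone (C1–C35 plus the ring oxygen) whose lactone carbinol C35 carries a (2S)-hexan-2-yl side chain (C36–C40). C1–C3 is a Z-configured, β-methylated enoate; the rest of the ring is a saturated chain with nine free secondary hydroxyls at C7, C9, C13, C17, C21, C25, C27, C29 and C33. Only a few stereocentres are neighbours: C7/C9 (syn-1,3), C25/C27 (syn) and C27/C29 (anti) in a 1,3,5-triol, C33/C35 (syn-1,3) and C35/C36 (anti). All other carbinols are three methylenes apart (1,5), so C13, C17, C21 and the clusters cannot control one another, and remote diastereomers will not be separable. Fragile elements are the Z-enoate (geometrical isomerisation, deconjugation, conjugate addition), the lactone on the hindered O35 next to the C33 hydroxyl (1,3-acyl shift) and every β-oxygenated carbonyl intermediate (elimination). The real difficulty is threefold: eleven stereocentres over forty carbons with high fidelity, telling O35 apart from nine other oxygens, and closing a 36-membered ring at the most hindered oxygen. The key step exploits the C10–C11–C12 trimethylene between carbinols C9 and C13: written as a C11≡C12 alkyne it makes C9 homopropargylic and C13 propargylic, so the ring can be closed there by alkyne metathesis and the alkyne then erased by hydrogenation.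

**Logic of the disconnections**

54 ⇒ 53. No skeletal bond is cut; the nine hydroxyls are traced back to one kind of silyl ether so that the last step is a single operation. The forward step must remove nine silyl groups without moving the acyl group from O35 to O33 and without touching the Z-enoate.

53 ⇒ 52. The C10–C12 trimethylene is traced back to a C11≡C12 alkyne. This puts a ring-closing handle where no stereocentre is at stake. The forward saturation must take the alkyne to the alkane and leave the trisubstituted, conjugated C2=C3 bond alone.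

52 ⇒ 51. The ring bond C11≡C12 is cut to give an open-chain diyne with two methyl caps. The ring is thereby formed far from the hindered O35, and the ester is made beforehand in an intermolecular step. The forward step needs a catalyst that sees only the two alkynes, and dilution to favour the ring over oligomers.

51 ⇒ 41 + 49 (through 50). The sp2–sp3 bond C3–C4 is cut. This separates the enoate head, already attached to O35, from the C4–C11 piece, and lets the Z geometry come from a vinyl iodide of fixed geometry. The forward step needs hydroboration of a terminal alkene in the presence of an internal alkyne and a coupling that retains geometry.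

41 ⇒ 37 + 39, and 39 ⇒ 38. The acyl bond O35–C1 is cut. The hindered alcohol then meets only a small, cheap C4 acid that can be used in excess, and 39 comes from 38 by anti addition of HI. The forward acylation must keep the Z geometry of the iodoalkene.

49 ⇒ 48 ⇒ 47 ⇒ 46 ⇒ 43 + 44, and 43 ⇒ 42. C4=C5 is cut (methylenation) and C10–C11 is cut (alkynyl opening of an epoxide). The syn-1,3-diol C7/C9 is then simply that of the chiral-pool diol 42. The epoxide opening must tolerate a tert-butyl ester and a free hydroxyl.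

37 ⇒ 36 ⇒ 35 ⇒ 34 ⇒ 33 ⇒ 32 ⇒ 19 + 30 (through 31). C28–C29 is cut, and the C27 carbinol is traced back to a ketone. This is the most convergent cut of the alcohol half and uses substrate control twice: the ether at O25 directs C29 (1,5-anti) and the new C29 hydroxyl directs C27 (1,3-anti). The price is a benzyl-type ether at O25, exchanged for silyl afterwards, and an ester on O35 that survives boron enolates and is the only group of its kind.

19 ⇒ 18 ⇒ 17 ⇒ 12 + 15 (through 16), and 15 ⇒ 13. C23–C24 is cut, and the methyl ketone is traced back to a 1,1-disubstituted alkene. C25 then comes from a chiral-pool epoxide. The alkene cleavage must spare the internal alkyne.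

12 ⇒ 11 ⇒ 9 + 6 (through 10), and 9 ⇒ 8 ⇒ 5 + 6 (through 7). C19–C20 and C15–C16 are cut. Each 1,5-diol link is read as a Grignard carbon plus the CH2 of a terminal epoxide; the same chiral C4 epoxide 6 supplies C17, then C21, and each time the next C–Br bond. The forward steps need the epoxide to react faster than the primary bromide.

5 ⇒ 4 ⇒ 3 ⇒ 1 + 2. The acyl–alkynyl bond C12–C13 is cut and C13 is traced back to a ketone. The methyl-capped alkyne and C13 are thus present from the first steps, so no later step has to install an alkyne. The consequence is that no step on this branch may hydrogenate.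

30 ⇒ 29 ⇒ 28 ⇒ 27. C29–C30 is cut (formyl addition to a terminal alkene) and C32–C33 is cut (allylation of an aldehyde). The three-methylene spacer and C33 arise in two C–C bond formations under reagent control.

27 ⇒ 26 ⇒ 25 ⇒ 24. C33–C34 is cut (vinyl opening of an epoxide; the alkene is later cleaved to the aldehyde). O35 is acylated as soon as it appears, which settles its differentiation from all other oxygens.

24 ⇒ 23 ⇒ 22 ⇒ 21 ⇒ 20. The C36–CH3 bond is cut. C35 and C36 come from an asymmetric epoxidation of an E-allylic alcohol followed by invertive methyl delivery. This gives the anti relationship without a mismatched addition to an α-branched aldehyde.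

**Other disconnections considered**

Alternative 1: The cut is at C8–C9 and C13–C14, on both sides of the anti (locally C2-symmetric) C9/C13 diol. Forward, pentane-1,5-diol A1 would be allylated at both carbinol carbons in one operation by an iridium catalyst with a chiral bisphosphine and an allyl ester as donor, and the product would be (4R,8R)-undeca-1,10-diene-4,8-diol A2.
- In favour: two stereocentres and two C–C bonds are made from A1 in one flask, with no stoichiometric chiral reagent and no redox adjustment. The double reaction should also raise enantiopurity, because the minor enantiomer is diverted to the meso isomer.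
- Against, here: the two alkene ends of A2 are homotopic but must become different things (C7 with its syn hydroxyl on one side, the C14–C17 chain on the other), so a statistical mono-functionalisation follows directly. Nine stereocentres and the ring closure remain, and a macrolactonisation at the hindered O35 would still be needed.
- Comparison: structurally it uses a symmetry element that the chosen plan ignores (C9 comes from 42, C13 from a ketone reduction, and they meet only in the ring closure). Mechanistically it is a carbonyl allylation by transfer hydrogenation that creates stereocentres, whereas the alkyne metathesis creates none. For C9 and C13 taken alone the alternative is the better in step economy, since A1 is a bulk chemical and A2 is one step away, and it needs no air-sensitive alkylidyne. Over the whole route the gain is lost to end differentiation and a separate macrocyclisation.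

Alternative 2: The cut is at C15–C16 and C18–C19, with C16–C18 from a chiral three-carbon chloro-epoxide. Forward, a lithiated C5–C15 dithiane would open the epoxide at C16, the alkoxide would close to the C17–C18 epoxide on warming, and a lithiated C19–C40 dithiane would open that in the same flask. The product would be the C5–C40 chain A3 with dithianes at C15 and C19 and a free C17 hydroxyl.
- In favour: two C–C bonds and the union of two large fragments in one flask, C17 from the chiral pool with no selectivity question, and a C17 hydroxyl that is already differentiated.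
- Against, here: C15 and C19 are plain methylenes in the target, so both dithianes of A3 must be reduced off with a nickel reagent before any alkene or alkyne is present, and sulfur residues would precede later metal-catalysed steps. Hindered 2-alkyldithiane anions need strongly basic conditions with coordinating additives. The ring is still open, so O35 must later be acylated intramolecularly.
- Comparison: structurally both plans read a 1,5-diol as an epoxide carbinol plus a one-carbon spacer (Grignard carbons at C15 and C19 with 6 in the chosen plan, dithiane carbons here). Mechanistically both unions are SN2 epoxide openings. On convergence the alternative is the better, since the chosen plan builds C13–C25 linearly. As a way of setting C17 the two are equal. On step count the advantage is spent on two desulfurisations, extra protecting-group exchanges and the macrolactonisation.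

Alternative 3: The cut is at C21–C22 and C24–C25, with C22–C24 from a bifunctional allylborane. Forward, a γ-borylated allylborane, made in situ from an allenylboronate and a chiral dialkylborane, would add first to a C25–C40 aldehyde; the resulting α-substituted allylboronate would then add to a C1–C21 aldehyde. The product would be the full C1–C40 chain A4, an (E)-23-ene-21,25-anti-diol.
- In favour: two remote stereocentres and two C–C bonds in one pot, reagent control at C25 with 1,3-chirality transfer to C21, and a union in the middle of the chain.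
- Against, here: it needs two long, fully elaborated aldehydes, one already carrying the Z-enoate. The C25 aldehyde has a β-silyloxy centre (C27) whose influence must be matched or overridden. The two new hydroxyls of A4 must be silylated and the new C23=C24 alkene saturated next to the enoate. The ring is again left to a seco-acid lactonisation at O35.
- Comparison: structurally it addresses the one anti-1,5 pair of the alcohol half, which the chosen plan takes from two chiral-pool epoxides (6 and 15) in separate steps. Mechanistically it relies on two closed six-membered allylboration transition states, against SN2 epoxide openings for these centres and a metallacyclobutadiene shuttle for the ring. In convergence and in stereocentres per operation the alternative is the better. In tolerance at the ring-closing stage (no activated seco acid, no late alkene beside the enoate) the chosen plan is the better. Overall step counts should be about equal.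

Key step: step 35

Remarks on the chemistry.
- Locants C1–C40 are those of the macrolactone (C1 lactone carbonyl, C35 the carbinol carrying the ring oxygen, C36–C40 the side chain). TBS = tert-butyldimethylsilyl, PMB = 4-methoxybenzyl, Piv = 2,2-dimethylpropanoyl.
- Assumption: 6, 13, 20 and 42 are taken as catalogue compounds of high enantiomeric (for 20, geometrical) purity; 6 is otherwise one hydrolytic kinetic resolution away from its racemate.
- Compounds 51 and 52 agree atom by atom with the target in chain lengths, the nine silyl ethers, the Z geometry, the ring size and all eleven configurations.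
- Design of the precursor: the C12 alkyne and C13 are carried from step 1. O35 is acylated with a small C4 iodo acid and the C4–C11 piece is then attached by cross-coupling, so the hindered alcohol never has to be esterified with a long, valuable acid.

Step 1
Reactants: 1 3-chloropropanoyl chloride; 2 trimethyl(prop-1-yn-1-yl)silane
Product: 3 1-chlorohex-4-yn-3-one
Conditions: AlCl3, CH2Cl2, −20 → 0 °C
Reagents that add atoms: none
Why: Friedel–Crafts-type acylation of an alkynylsilane; the acylium ion attacks the silicon-bearing alkyne carbon (β-silyl stabilisation) and loss of silicon gives the ynone, which forms C12–C13 and brings the methyl cap.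

Step 2
Reactants: 3 1-chlorohex-4-yn-3-one
Product: 4 (3S)-1-chlorohex-4-yn-3-ol
Conditions: Ru[(S,S)-TsNCH(Ph)CH(Ph)NH](p-cymene) (1 mol%), i-PrOH, rt
Reagents that add atoms: none
Why: Noyori asymmetric transfer hydrogenation of an alkynyl ketone; the alkynyl group takes the place of the aryl group in the ordered six-membered transition state, so the (S,S) catalyst should give the (S)-carbinol (C13). The base-free 16-electron catalyst avoids β-elimination of chloride.

Step 3
Reactants: 4 (3S)-1-chlorohex-4-yn-3-ol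
Product: 5 tert-butyl{[(3S)-1-chlorohex-4-yn-3-yl]oxy}dimethylsilane
Conditions: TBSCl, imidazole, DMF, rt
Reagents that add atoms: tert-butyl(chloro)dimethylsilane, CC(C)(C)[Si](C)(C)Cl
Why: Standard silylation of an unhindered secondary alcohol; the primary chloride is inert.

Step 4
Reactants: 5 tert-butyl{[(3S)-1-chlorohex-4-yn-3-yl]oxy}dimethylsilane; 6 (2S)-2-(2-bromoethyl)oxirane
Product: 8 (3R,7S)-1-bromo-7-(TBSO)dec-8-yn-3-ol, via Grignard reagent 7 (not isolated)
Conditions: Mg, BrCH2CH2Br (cat.), THF, 50 °C; then CuI (10 mol%), 6, THF, −40 → −20 °C; aq NH4Cl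
Reagents that add atoms: none
Why: Copper-catalysed opening of a terminal epoxide by an alkyl Grignard reagent at the CH2 terminus (forms C15–C16); at low temperature this should outrun coupling at the primary C–Br bond. C17 comes unchanged from 6.

Step 5
Reactants: 8 (3R,7S)-1-bromo-7-(TBSO)dec-8-yn-3-ol
Product: 9 (3R,7S)-1-bromo-3,7-bis(TBSO)dec-8-yne
Conditions: TBSOTf, 2,6-lutidine, CH2Cl2, −78 °C
Reagents that add atoms: tert-butyldimethylsilyl trifluoromethanesulfonate, CC(C)(C)[Si](C)(C)OS(=O)(=O)C(F)(F)F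
Why: Silylation with the silyl triflate and a non-nucleophilic base is fast at low temperature and leaves the primary bromide untouched.

Step 6
Reactants: 9 (3R,7S)-1-bromo-3,7-bis(TBSO)dec-8-yne; 6 (2S)-2-(2-bromoethyl)oxirane
Product: 11 (3R,7S,11S)-1-bromo-7,11-bis(TBSO)tetradec-12-yn-3-ol, via Grignard reagent 10 (not isolated)
Conditions: Mg, THF, rt; then CuI (10 mol%), 6, THF, −40 → −20 °C; aq NH4Cl
Reagents that add atoms: none
Why: Second copper-catalysed Grignard opening of the same epoxide (forms C19–C20); the γ-silyloxy Grignard reagent is stable and C21 comes unchanged from 6.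

Step 7
Reactants: 11 (3R,7S,11S)-1-bromo-7,11-bis(TBSO)tetradec-12-yn-3-ol
Product: 12 (3R,7S,11S)-1-bromo-3,7,11-tris(TBSO)tetradec-12-yne
Conditions: TBSOTf, 2,6-lutidine, CH2Cl2, −78 °C
Reagents that add atoms: tert-butyldimethylsilyl trifluoromethanesulfonate, CC(C)(C)[Si](C)(C)OS(=O)(=O)C(F)(F)F
Why: Silylation as in step 5.

Step 8
Reactants: 13 (2R)-2-(chloromethyl)oxirane
Product: 15 (2R)-2-(2-methylprop-2-en-1-yl)oxirane, via chlorohydrin 14 (not isolated)
Conditions: CH2=C(CH3)MgBr, CuI (5 mol%), THF, −40 °C; then aq NaOH, rt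
Reagents that add atoms: isopropenylmagnesium bromide, CC(=C)[Mg]Br
Why: Copper-catalysed Grignard opening at the epoxide CH2, then base-induced closure of the chlorohydrin onto the former CH2Cl carbon; the C–O bond of the stereocentre is never broken, so the configuration (future C25) is kept.

Step 9
Reactants: 12 (3R,7S,11S)-1-bromo-3,7,11-tris(TBSO)tetradec-12-yne; 15 (2R)-2-(2-methylprop-2-en-1-yl)oxirane
Product: 17 (4S,8S,12S,16S)-8,12,16-tris(TBSO)-2-methylnonadec-1-en-17-yn-4-ol, via Grignard reagent 16 (not isolated)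
Conditions: Mg, THF, rt; then CuI (10 mol%), 15, THF, −40 → −20 °C; aq NH4Cl
Reagents that add atoms: none
Why: Third copper-catalysed epoxide opening by a Grignard reagent (forms C23–C24); C25 comes from 15 and the methallyl group is a latent methyl ketone.

Step 10
Reactants: 17 (4S,8S,12S,16S)-8,12,16-tris(TBSO)-2-methylnonadec-1-en-17-yn-4-ol
Product: 18 the 4-(4-methoxybenzyl) ether of 17
Conditions: NaH, 4-MeOC6H4CH2Cl, n-Bu4NI (cat.), THF/DMF, 0 °C → rt
Reagents that add atoms: 4-methoxybenzyl chloride, COc1ccc(CCl)cc1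
Why: Williamson etherification; the benzyl-type ether at O25 is needed to direct the aldol of step 21, and nothing else in 17 is base-sensitive.

Step 11
Reactants: 18 the 4-(4-methoxybenzyl) ether of 17
Product: 19 (4S,8S,12S,16S)-8,12,16-tris(TBSO)-4-(PMBO)nonadec-17-yn-2-one (C12–C28 methyl ketone)
Conditions: OsO4 (2 mol%), NaIO4, 2,6-lutidine, dioxane/H2O, rt
Reagents that add atoms: osmium tetroxide, O=[Os](=O)(=O)=O; sodium periodate, [Na+].[O-]I(=O)(=O)=O
Why: Lemieux–Johnson cleavage of the 1,1-disubstituted alkene to the methyl ketone; dihydroxylation of the internal alkyne is far slower, and the PMB ether, unlike under ozone, is not at risk.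

Step 12
Reactants: 20 (2E)-hept-2-en-1-ol
Product: 21 [(2R,3R)-3-butyloxiran-2-yl]methanol
Conditions: Ti(Oi-Pr)4 (5 mol%), D-(−)-diethyl tartrate (6 mol%), t-BuOOH, 4 Å MS, CH2Cl2, −20 °C
Reagents that add atoms: tert-butyl hydroperoxide, CC(C)(C)OO
Why: Sharpless asymmetric epoxidation; the titanium tartrate dimer delivers oxygen to one face of the E-allylic alcohol, and the D-tartrate should give the (2R,3R)-epoxide, which sets C35.

Step 13
Reactants: 21 [(2R,3R)-3-butyloxiran-2-yl]methanol
Product: 22 (2S,3S)-3-methylheptane-1,2-diol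
Conditions: AlMe3 (3 equiv), hexane/CH2Cl2, 0 °C → rt
Reagents that add atoms: trimethylaluminium, C[Al](C)C
Why: Regioselective opening of a 2,3-epoxy alcohol by a trialkylaluminium at C3 through the aluminium alkoxide; methyl is delivered with inversion, which sets C36 anti to O35.

Step 14
Reactants: 22 (2S,3S)-3-methylheptane-1,2-diol
Product: 24 (2S)-2-[(2S)-hexan-2-yl]oxirane, via primary tosylate 23 (not isolated)
Conditions: NaH (2.2 equiv), 1-(p-toluenesulfonyl)imidazole, THF, 0 °C → rt
Reagents that add atoms: none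
Why: Selective sulfonylation of the primary hydroxyl followed by intramolecular Williamson closure; the C35–O bond is untouched, so the configuration is kept.

Step 15
Reactants: 24 (2S)-2-[(2S)-hexan-2-yl]oxirane
Product: 25 (4R,5S)-5-methylnon-1-en-4-ol
Conditions: CH2=CHMgBr, CuI (10 mol%), THF, −30 °C; aq NH4Cl
Reagents that add atoms: vinylmagnesium bromide, C=C[Mg]Br
Why: Copper-catalysed epoxide opening at the CH2 terminus forms C33–C34 and releases O35 as the only hydroxyl of the fragment.

Step 16
Reactants: 25 (4R,5S)-5-methylnon-1-en-4-ol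
Product: 26 (4R,5S)-5-methylnon-1-en-4-yl pivalate
Conditions: t-BuCOCl, pyridine, DMAP (cat.), CH2Cl2, 40 °C
Reagents that add atoms: pivaloyl chloride, CC(C)(C)C(=O)Cl
Why: DMAP-catalysed acylation; the pivalate cannot be enolised, is slow to migrate and will be the only ester on the alcohol half, so O35 stays distinguishable to the end.

Step 17
Reactants: 26 (4R,5S)-5-methylnon-1-en-4-yl pivalate
Product: 27 (3R,4S)-4-methyl-1-oxooctan-3-yl pivalate
Conditions: O3, CH2Cl2, −78 °C; then PPh3
Reagents that add atoms: ozone, [O-][O+]=O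
Why: Ozonolysis with reductive work-up turns the vinyl group into the C33 aldehyde; the β-acyloxy aldehyde is used at once to avoid elimination.

Step 18
Reactants: 27 (3R,4S)-4-methyl-1-oxooctan-3-yl pivalate
Product: 28 (4R,6R,7S)-4-hydroxy-7-methylundec-1-en-6-yl pivalate
Conditions: (+)-Ipc2B(allyl), Et2O, −78 °C; then NaBO3·4H2O, THF/H2O, rt
Reagents that add atoms: (+)-B-allyldiisopinocampheylborane, C=CCB(C1CC2CC(C1C)C2(C)C)C1CC2CC(C1C)C2(C)C
Why: Brown allylboration through a chair transition state; the isopinocampheyl ligands of this reagent (the one derived from (−)-α-pinene) direct allyl to the Re face and should set C33 (R), syn to O35, while the β-acyloxy group exerts little bias. C32–C33 is formed, and the mild perborate work-up spares the ester.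

Step 19
Reactants: 28 (4R,6R,7S)-4-hydroxy-7-methylundec-1-en-6-yl pivalate
Product: 29 (4R,6R,7S)-4-(TBSO)-7-methylundec-1-en-6-yl pivalate
Conditions: TBSOTf, 2,6-lutidine, CH2Cl2, −78 °C
Reagents that add atoms: tert-butyldimethylsilyl trifluoromethanesulfonate, CC(C)(C)[Si](C)(C)OS(=O)(=O)C(F)(F)F
Why: Silylation of the new secondary alcohol under conditions that do not induce acyl migration.

Step 20
Reactants: 29 (4R,6R,7S)-4-(TBSO)-7-methylundec-1-en-6-yl pivalate
Product: 30 (5R,7R,8S)-5-(TBSO)-8-methyl-1-oxododecan-7-yl pivalate (C29–C40 aldehyde)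
Conditions: Rh(acac)(CO)2 (1 mol%), Xantphos (4 mol%), CO/H2 (1:1, 10 bar), toluene, 70 °C
Reagents that add atoms: carbon monoxide, [C-]#[O+]
Why: Rhodium-catalysed hydroformylation; the wide-bite-angle bisphosphine favours the linear aldehyde, adding C29 to the terminal alkene and completing the three-methylene spacer; ester and silyl ether are inert.

Step 21
Reactants: 19 C12–C28 methyl ketone; 30 C29–C40 aldehyde
Product: 32 C12–C40 aldol adduct (29-hydroxy-27-ketone), via boron enolate 31 (not isolated)
Conditions: (c-C6H11)2BCl, Et3N, Et2O, −78 → 0 °C; then 30, −78 → −20 °C; H2O2, pH 7 buffer, MeOH, 0 °C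
Reagents that add atoms: none
Why: Boron aldol reaction of a β-alkoxy methyl ketone; kinetic enolisation occurs on the methyl side, and the β-PMB ether steers the aldehyde in the boat-like transition state (1,5-anti induction). This should set C29 anti to C25 and forms C28–C29.

Step 22
Reactants: 32 C12–C40 aldol adduct
Product: 33 C12–C40 27,29-diol
Conditions: Me4NBH(OAc)3, MeCN/AcOH, −25 °C
Reagents that add atoms: none
Why: Evans–Saksena reduction; the acetoxyborohydride exchanges onto the C29 hydroxyl and delivers hydride intramolecularly through a chair, giving the 1,3-anti diol. C27 is thereby also syn to C25.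

Step 23
Reactants: 33 C12–C40 27,29-diol
Product: 34 C12–C40 27,29-bis(TBS) ether (25-OPMB, 35-OPiv)
Conditions: TBSOTf, 2,6-lutidine, CH2Cl2, −78 → 0 °C
Reagents that add atoms: tert-butyldimethylsilyl trifluoromethanesulfonate, CC(C)(C)[Si](C)(C)OS(=O)(=O)C(F)(F)F
Why: Double silylation of the anti-diol; the silyl triflate is needed for the flanked C27 hydroxyl.

Step 24
Reactants: 34 C12–C40 27,29-bis(TBS) ether
Product: 35 C12–C40 25-alcohol
Conditions: DDQ, CH2Cl2/pH 7 buffer, 0 °C
Reagents that add atoms: none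
Why: Oxidative cleavage of the PMB ether by hydride abstraction and hydrolysis of the oxocarbenium ion; silyl ethers, pivalate and the internal alkyne are inert, and no free neighbouring hydroxyl is present to trap the cation as an acetal.

Step 25
Reactants: 35 C12–C40 25-alcohol
Product: 36 C12–C40 heptakis-TBS 35-pivalate
Conditions: TBSOTf, 2,6-lutidine, CH2Cl2, −78 °C
Reagents that add atoms: tert-butyldimethylsilyl trifluoromethanesulfonate, CC(C)(C)[Si](C)(C)OS(=O)(=O)C(F)(F)F
Why: Silylation of O25 makes all oxygens except O35 identical.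

Step 26
Reactants: 36 C12–C40 heptakis-TBS 35-pivalate
Product: 37 C12–C40 alcohol half (35-OH free)
Conditions: i-Bu2AlH, CH2Cl2, −78 °C; Rochelle salt
Reagents that add atoms: none
Why: Reductive cleavage of the only ester; silyl ethers and the internal alkyne do not react with the aluminium hydride at low temperature, so O35 alone is set free.

Step 27
Reactants: 38 but-2-ynoic acid
Product: 39 (2Z)-3-iodobut-2-enoic acid
Conditions: NaI, AcOH, 110 °C
Reagents that add atoms: sodium iodide, [Na+].[I-]
Why: Conjugate hydroiodination of an ynoic acid; anti addition of HI puts iodine cis to the carboxyl group, which fixes the later Z geometry of C2=C3.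

Step 28
Reactants: 37 C12–C40 alcohol half; 39 (2Z)-3-iodobut-2-enoic acid
Product: 41 O35 (2Z)-3-iodobut-2-enoate of the alcohol half, via acid chloride 40 (not isolated)
Conditions: (COCl)2, DMF (cat.), CH2Cl2, 0 °C → rt; then 37, pyridine, DMAP (cat.), CH2Cl2, 0 °C → rt
Reagents that add atoms: none
Why: Acylation of the hindered C35 alcohol by a small, cheap acid chloride used in excess (nucleophilic catalysis by DMAP); C2=C3 is not involved, so the Z-iodoalkene should be kept.

Step 29
Reactants: 42 tert-butyl (3R,5S)-6-chloro-3,5-dihydroxyhexanoate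
Product: 43 tert-butyl (3R)-3-hydroxy-4-[(2S)-oxiran-2-yl]butanoate
Conditions: K2CO3, MeOH, 0 °C → rt
Reagents that add atoms: none
Why: Intramolecular Williamson closure of the chlorohydrin (3-exo-tet); the tert-butyl ester resists methanolysis and lactonisation, and the stereocentres (future C7, C9) are untouched.

Step 30
Reactants: 43 tert-butyl (3R)-3-hydroxy-4-[(2S)-oxiran-2-yl]butanoate; 44 propyne
Product: 46 tert-butyl (3R,5R)-3,5-dihydroxynon-7-ynoate, via propynyllithium 45 (not isolated)
Conditions: n-BuLi, THF, −78 °C; BF3·OEt2, −78 °C; then 43 (3.5 equiv of 45 and BF3·OEt2)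
Reagents that add atoms: none
Why: BF3-assisted opening of a terminal epoxide by a lithium acetylide at the CH2 terminus (forms C10–C11 and brings the methyl cap); the alkynyl–boron species does not add to the tert-butyl ester, and the excess reagent covers the free hydroxyl.

Step 31
Reactants: 46 tert-butyl (3R,5R)-3,5-dihydroxynon-7-ynoate
Product: 47 tert-butyl (3R,5R)-3,5-bis(TBSO)non-7-ynoate
Conditions: TBSCl, imidazole, DMF, 40 °C
Reagents that add atoms: tert-butyl(chloro)dimethylsilane, CC(C)(C)[Si](C)(C)Cl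
Why: Double silylation of the syn-diol; the chloride/imidazole system is chosen because silyl triflates can attack tert-butyl esters.

Step 32
Reactants: 47 tert-butyl (3R,5R)-3,5-bis(TBSO)non-7-ynoate
Product: 48 (3R,5R)-3,5-bis(TBSO)non-7-ynal
Conditions: i-Bu2AlH (1.1 equiv), toluene, −78 °C
Reagents that add atoms: none
Why: Partial reduction of the ester; the tetrahedral aluminium hemiacetal of a tert-butyl ester is stable at −78 °C and gives the aldehyde on work-up.

Step 33
Reactants: 48 (3R,5R)-3,5-bis(TBSO)non-7-ynal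
Product: 49 (4S,6R)-4,6-bis(TBSO)dec-1-en-8-yne
Conditions: Ph3PCH3Br, KN(SiMe3)2, THF, 0 °C; then 48, −78 → 0 °C
Reagents that add atoms: methyltriphenylphosphonium bromide, C[P+](c1ccccc1)(c1ccccc1)c1ccccc1.[Br-]
Why: Wittig methylenation adds C4; the non-stabilised ylide reacts with the aldehyde faster than it can induce β-elimination of the silyloxy group.

Step 34
Reactants: 49 (4S,6R)-4,6-bis(TBSO)dec-1-en-8-yne; 41 O35 (2Z)-3-iodobut-2-enoate of the alcohol half
Product: 51 ester-linked bis(methylalkyne), the ring-closure precursor, via alkylborane 50 (not isolated)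
Conditions: 9-BBN, THF, rt; then 41, Pd(dppf)Cl2 (10 mol%), AsPh3, Cs2CO3, DMF/THF/H2O, rt
Reagents that add atoms: none
Why: 9-BBN hydroborates the terminal alkene chemoselectively (internal alkynes react far more slowly); B-alkyl Suzuki–Miyaura coupling with the vinyl iodide then forms C3–C4 with retention of geometry and gives the Z-trisubstituted enoate.

Step 35
Reactants: 51 ester-linked bis(methylalkyne)
Product: 52 nonakis-TBS 11,12-didehydro macrolactone (36-membered cycloalkyne)
Conditions: Mo(≡CC6H4-4-OMe)(OSiPh3)3 (20 mol%), 5 Å MS, toluene (0.002 M), 80 °C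
Reagents that add atoms: none
Why: The molybdenum alkylidyne adds one methyl-capped alkyne across Mo≡C in a [2+2] sense to a metallacyclobutadiene, which cycloreverts to leave the substrate bound as a new alkylidyne; this engages the second alkyne of the same molecule in the same way, forms C11≡C12 and expels but-2-yne, which the 5 Å sieves absorb so that the equilibrium is drawn to the ring. The closest known reaction type is ring-closing alkyne metathesis of ester-linked bis(methylalkynes) with molybdenum alkylidyne silanolate catalysts in macrolide synthesis. The single ring (36-membered, C1–C35 and the oxygen) is closed end to end between the two chain termini and is large enough to hold a linear C–C≡C–C unit without strain. No stereocentre is formed, so nothing has to be controlled beyond the integrity of the eleven present. The step needs chemoselectivity for the two C≡C units over the Z-enoate, the ester and nine silyl ethers, which the alkylidyne provides because it does not engage alkenes or carbonyl groups. It also needs cyclisation over acyclic diyne oligomerisation, which high dilution, reversibility and the removal of but-2-yne should secure. The methyl caps keep both alkynes internal and prevent the polymerisation that terminal alkynes undergo; the propargylic silyl ether at C13 slows the catalyst, hence the heating.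

Step 36
Reactants: 52 nonakis-TBS 11,12-didehydro macrolactone
Product: 53 nonakis-TBS macrolactone (C10–C12 saturated)
Conditions: H2 (1–4 bar), RhCl(PPh3)3 (20 mol%), benzene/EtOH (1:1), rt
Reagents that add atoms: none
Why: Homogeneous hydrogenation; the alkyne and the cis-alkene derived from it bind to the rhodium hydride, whereas the trisubstituted, conjugated C2=C3 bond is too hindered and electron-poor, so the Z-enoate should survive, and no propargylic C–O hydrogenolysis is expected with this catalyst.

Step 37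
Reactants: 53 nonakis-TBS macrolactone
Product: 54 CNP0126363.4 (the target nonaol macrolactone)
Conditions: HF·pyridine, pyridine, THF, 0 °C → rt
Reagents that add atoms: none
Why: Global desilylation by buffered fluoride; the mildly acidic, non-basic medium should avoid acyl shift from O35 to O33 and leave the Z-enoate untouched.

**Compound list**

1 | 3-chloropropanoyl chloride | O=C(Cl)CCCl | starting material
2 | trimethyl(prop-1-yn-1-yl)silane | CC#C[Si](C)(C)C | starting material
3 | 1-chlorohex-4-yn-3-one | CC#CC(=O)CCCl | intermediate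
4 | (3S)-1-chlorohex-4-yn-3-ol | ClCC[C@H](O)C#CC | intermediate
5 | tert-butyl{[(3S)-1-chlorohex-4-yn-3-yl]oxy}dimethylsilane | ClCC[C@H](O[Si](C)(C)C(C)(C)C)C#CC | intermediate
6 | (2S)-2-(2-bromoethyl)oxirane | BrCC[C@H]1CO1 | starting material
7 | {(3S)-3-[(tert-butyldimethylsilyl)oxy]hex-4-yn-1-yl}magnesium chloride | Cl[Mg]CC[C@H](O[Si](C)(C)C(C)(C)C)C#CC | intermediate
8 | (3R,7S)-1-bromo-7-[(tert-butyldimethylsilyl)oxy]dec-8-yn-3-ol | BrCC[C@H](O)CCC[C@H](O[Si](C)(C)C(C)(C)C)C#CC | intermediate
9 | (3R,7S)-1-bromo-3,7-bis[(tert-butyldimethylsilyl)oxy]dec-8-yne | BrCC[C@H](O[Si](C)(C)C(C)(C)C)CCC[C@H](O[Si](C)(C)C(C)(C)C)C#CC | intermediate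
10 | {(3R,7S)-3,7-bis[(tert-butyldimethylsilyl)oxy]dec-8-yn-1-yl}magnesium bromide | Br[Mg]CC[C@H](O[Si](C)(C)C(C)(C)C)CCC[C@H](O[Si](C)(C)C(C)(C)C)C#CC | intermediate
11 | (3R,7S,11S)-1-bromo-7,11-bis[(tert-butyldimethylsilyl)oxy]tetradec-12-yn-3-ol | BrCC[C@H](O)CCC[C@H](O[Si](C)(C)C(C)(C)C)CCC[C@H](O[Si](C)(C)C(C)(C)C)C#CC | intermediate
12 | (3R,7S,11S)-1-bromo-3,7,11-tris[(tert-butyldimethylsilyl)oxy]tetradec-12-yne | BrCC[C@H](O[Si](C)(C)C(C)(C)C)CCC[C@H](O[Si](C)(C)C(C)(C)C)CCC[C@H](O[Si](C)(C)C(C)(C)C)C#CC | intermediate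
13 | (2R)-2-(chloromethyl)oxirane | ClC[C@H]1CO1 | starting material
14 | (2R)-1-chloro-4-methylpent-4-en-2-ol | ClC[C@H](O)CC(C)=C | intermediate
15 | (2R)-2-(2-methylprop-2-en-1-yl)oxirane | CC(=C)C[C@@H]1CO1 | intermediate
16 | {(3R,7S,11S)-3,7,11-tris[(tert-butyldimethylsilyl)oxy]tetradec-12-yn-1-yl}magnesium bromide | Br[Mg]CC[C@H](O[Si](C)(C)C(C)(C)C)CCC[C@H](O[Si](C)(C)C(C)(C)C)CCC[C@H](O[Si](C)(C)C(C)(C)C)C#CC | intermediate
17 | (4S,8S,12S,16S)-8,12,16-tris[(tert-butyldimethylsilyl)oxy]-2-methylnonadec-1-en-17-yn-4-ol | C=C(C)C[C@@H](O)CCC[C@H](O[Si](C)(C)C(C)(C)C)CCC[C@H](O[Si](C)(C)C(C)(C)C)CCC[C@H](O[Si](C)(C)C(C)(C)C)C#CC | intermediate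
18 | 1-methoxy-4-({[(4S,8S,12S,16S)-8,12,16-tris[(tert-butyldimethylsilyl)oxy]-2-methylnonadec-1-en-17-yn-4-yl]oxy}methyl)benzene | C=C(C)C[C@@H](OCc1ccc(OC)cc1)CCC[C@H](O[Si](C)(C)C(C)(C)C)CCC[C@H](O[Si](C)(C)C(C)(C)C)CCC[C@H](O[Si](C)(C)C(C)(C)C)C#CC | intermediate
19 | (4S,8S,12S,16S)-8,12,16-tris[(tert-butyldimethylsilyl)oxy]-4-[(4-methoxyphenyl)methoxy]nonadec-17-yn-2-one (C12–C28) | CC(=O)C[C@@H](OCc1ccc(OC)cc1)CCC[C@H](O[Si](C)(C)C(C)(C)C)CCC[C@H](O[Si](C)(C)C(C)(C)C)CCC[C@H](O[Si](C)(C)C(C)(C)C)C#CC | intermediate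
20 | (2E)-hept-2-en-1-ol | CCCC/C=C/CO | starting material
21 | [(2R,3R)-3-butyloxiran-2-yl]methanol | CCCC[C@H]1O[C@@H]1CO | intermediate
22 | (2S,3S)-3-methylheptane-1,2-diol | CCCC[C@H](C)[C@H](O)CO | intermediate
23 | (2S,3S)-2-hydroxy-3-methylheptyl 4-methylbenzenesulfonate | CCCC[C@H](C)[C@H](O)COS(=O)(=O)c1ccc(C)cc1 | intermediate
24 | (2S)-2-[(2S)-hexan-2-yl]oxirane | CCCC[C@H](C)[C@H]1CO1 | intermediate
25 | (4R,5S)-5-methylnon-1-en-4-ol | CCCC[C@H](C)[C@H](O)CC=C | intermediate
26 | (4R,5S)-5-methylnon-1-en-4-yl 2,2-dimethylpropanoate | CCCC[C@H](C)[C@H](OC(=O)C(C)(C)C)CC=C | intermediate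
27 | (3R,4S)-4-methyl-1-oxooctan-3-yl 2,2-dimethylpropanoate | CCCC[C@H](C)[C@H](OC(=O)C(C)(C)C)CC=O | intermediate
28 | (4R,6R,7S)-4-hydroxy-7-methylundec-1-en-6-yl 2,2-dimethylpropanoate | CCCC[C@H](C)[C@H](OC(=O)C(C)(C)C)C[C@H](O)CC=C | intermediate
29 | (4R,6R,7S)-4-[(tert-butyldimethylsilyl)oxy]-7-methylundec-1-en-6-yl 2,2-dimethylpropanoate | CCCC[C@H](C)[C@H](OC(=O)C(C)(C)C)C[C@H](O[Si](C)(C)C(C)(C)C)CC=C | intermediate
30 | (5R,7R,8S)-5-[(tert-butyldimethylsilyl)oxy]-8-methyl-1-oxododecan-7-yl 2,2-dimethylpropanoate (C29–C40) | CCCC[C@H](C)[C@H](OC(=O)C(C)(C)C)C[C@H](O[Si](C)(C)C(C)(C)C)CCCC=O | intermediate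
31 | dicyclohexylboron enolate of 19 (O-borylated C27=C28 enol) | C=C(OB(C1CCCCC1)C1CCCCC1)C[C@@H](OCc1ccc(OC)cc1)CCC[C@H](O[Si](C)(C)C(C)(C)C)CCC[C@H](O[Si](C)(C)C(C)(C)C)CCC[C@H](O[Si](C)(C)C(C)(C)C)C#CC | intermediate
32 | (5S,6R,8R,12S,16S,20S,24S,28S)-8,20,24,28-tetrakis[(tert-butyldimethylsilyl)oxy]-12-hydroxy-16-[(4-methoxyphenyl)methoxy]-5-methyl-14-oxohentriacont-29-yn-6-yl 2,2-dimethylpropanoate (C12–C40; hentriacontyne C6, C12, C14, C16 = macrolide C35, C29, C27, C25) | CCCC[C@H](C)[C@H](OC(=O)C(C)(C)C)C[C@H](O[Si](C)(C)C(C)(C)C)CCC[C@H](O)CC(=O)C[C@@H](OCc1ccc(OC)cc1)CCC[C@H](O[Si](C)(C)C(C)(C)C)CCC[C@H](O[Si](C)(C)C(C)(C)C)CCC[C@H](O[Si](C)(C)C(C)(C)C)C#CC | intermediate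
33 | (5S,6R,8R,12S,14R,16S,20S,24S,28S)-8,20,24,28-tetrakis[(tert-butyldimethylsilyl)oxy]-12,14-dihydroxy-16-[(4-methoxyphenyl)methoxy]-5-methylhentriacont-29-yn-6-yl 2,2-dimethylpropanoate | CCCC[C@H](C)[C@H](OC(=O)C(C)(C)C)C[C@H](O[Si](C)(C)C(C)(C)C)CCC[C@H](O)C[C@@H](O)C[C@@H](OCc1ccc(OC)cc1)CCC[C@H](O[Si](C)(C)C(C)(C)C)CCC[C@H](O[Si](C)(C)C(C)(C)C)CCC[C@H](O[Si](C)(C)C(C)(C)C)C#CC | intermediate
34 | (5S,6R,8R,12S,14S,16S,20S,24S,28S)-8,12,14,20,24,28-hexakis[(tert-butyldimethylsilyl)oxy]-16-[(4-methoxyphenyl)methoxy]-5-methylhentriacont-29-yn-6-yl 2,2-dimethylpropanoate | CCCC[C@H](C)[C@H](OC(=O)C(C)(C)C)C[C@H](O[Si](C)(C)C(C)(C)C)CCC[C@H](O[Si](C)(C)C(C)(C)C)C[C@@H](O[Si](C)(C)C(C)(C)C)C[C@@H](OCc1ccc(OC)cc1)CCC[C@H](O[Si](C)(C)C(C)(C)C)CCC[C@H](O[Si](C)(C)C(C)(C)C)CCC[C@H](O[Si](C)(C)C(C)(C)C)C#CC | intermediate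
35 | (5S,6R,8R,12S,14S,16S,20S,24S,28S)-8,12,14,20,24,28-hexakis[(tert-butyldimethylsilyl)oxy]-16-hydroxy-5-methylhentriacont-29-yn-6-yl 2,2-dimethylpropanoate | CCCC[C@H](C)[C@H](OC(=O)C(C)(C)C)C[C@H](O[Si](C)(C)C(C)(C)C)CCC[C@H](O[Si](C)(C)C(C)(C)C)C[C@@H](O[Si](C)(C)C(C)(C)C)C[C@@H](O)CCC[C@H](O[Si](C)(C)C(C)(C)C)CCC[C@H](O[Si](C)(C)C(C)(C)C)CCC[C@H](O[Si](C)(C)C(C)(C)C)C#CC | intermediate
36 | (5S,6R,8R,12S,14S,16S,20R,24S,28S)-8,12,14,16,20,24,28-heptakis[(tert-butyldimethylsilyl)oxy]-5-methylhentriacont-29-yn-6-yl 2,2-dimethylpropanoate | CCCC[C@H](C)[C@H](OC(=O)C(C)(C)C)C[C@H](O[Si](C)(C)C(C)(C)C)CCC[C@H](O[Si](C)(C)C(C)(C)C)C[C@@H](O[Si](C)(C)C(C)(C)C)C[C@@H](O[Si](C)(C)C(C)(C)C)CCC[C@H](O[Si](C)(C)C(C)(C)C)CCC[C@H](O[Si](C)(C)C(C)(C)C)CCC[C@H](O[Si](C)(C)C(C)(C)C)C#CC | intermediate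
37 | (5S,6R,8R,12S,14S,16S,20R,24S,28S)-8,12,14,16,20,24,28-heptakis[(tert-butyldimethylsilyl)oxy]-5-methylhentriacont-29-yn-6-ol (C12–C40 alcohol half, 35-OH free) | CCCC[C@H](C)[C@H](O)C[C@H](O[Si](C)(C)C(C)(C)C)CCC[C@H](O[Si](C)(C)C(C)(C)C)C[C@@H](O[Si](C)(C)C(C)(C)C)C[C@@H](O[Si](C)(C)C(C)(C)C)CCC[C@H](O[Si](C)(C)C(C)(C)C)CCC[C@H](O[Si](C)(C)C(C)(C)C)CCC[C@H](O[Si](C)(C)C(C)(C)C)C#CC | intermediate
38 | but-2-ynoic acid | CC#CC(=O)O | starting material
39 | (2Z)-3-iodobut-2-enoic acid | I/C(C)=C\C(=O)O | intermediate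
40 | (2Z)-3-iodobut-2-enoyl chloride | I/C(C)=C\C(Cl)=O | intermediate
41 | (5S,6R,8R,12S,14S,16S,20R,24S,28S)-8,12,14,16,20,24,28-heptakis[(tert-butyldimethylsilyl)oxy]-5-methylhentriacont-29-yn-6-yl (2Z)-3-iodobut-2-enoate | CCCC[C@H](C)[C@H](OC(=O)/C=C(C)\I)C[C@H](O[Si](C)(C)C(C)(C)C)CCC[C@H](O[Si](C)(C)C(C)(C)C)C[C@@H](O[Si](C)(C)C(C)(C)C)C[C@@H](O[Si](C)(C)C(C)(C)C)CCC[C@H](O[Si](C)(C)C(C)(C)C)CCC[C@H](O[Si](C)(C)C(C)(C)C)CCC[C@H](O[Si](C)(C)C(C)(C)C)C#CC | intermediate
42 | tert-butyl (3R,5S)-6-chloro-3,5-dihydroxyhexanoate | ClC[C@@H](O)C[C@@H](O)CC(=O)OC(C)(C)C | starting material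
43 | tert-butyl (3R)-3-hydroxy-4-[(2S)-oxiran-2-yl]butanoate | C1O[C@H]1C[C@@H](O)CC(=O)OC(C)(C)C | intermediate
44 | propyne | CC#C | starting material
45 | prop-1-yn-1-yllithium | [Li]C#CC | intermediate
46 | tert-butyl (3R,5R)-3,5-dihydroxynon-7-ynoate | CC#CC[C@@H](O)C[C@@H](O)CC(=O)OC(C)(C)C | intermediate
47 | tert-butyl (3R,5R)-3,5-bis[(tert-butyldimethylsilyl)oxy]non-7-ynoate | CC#CC[C@@H](O[Si](C)(C)C(C)(C)C)C[C@@H](O[Si](C)(C)C(C)(C)C)CC(=O)OC(C)(C)C | intermediate
48 | (3R,5R)-3,5-bis[(tert-butyldimethylsilyl)oxy]non-7-ynal | CC#CC[C@@H](O[Si](C)(C)C(C)(C)C)C[C@@H](O[Si](C)(C)C(C)(C)C)CC=O | intermediate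
49 | (4S,6R)-4,6-bis[(tert-butyldimethylsilyl)oxy]dec-1-en-8-yne (C4–C11 with methyl cap) | CC#CC[C@@H](O[Si](C)(C)C(C)(C)C)C[C@@H](O[Si](C)(C)C(C)(C)C)CC=C | intermediate
50 | 9-{(4S,6R)-4,6-bis[(tert-butyldimethylsilyl)oxy]dec-8-yn-1-yl}-9-borabicyclo[3.3.1]nonane | CC#CC[C@@H](O[Si](C)(C)C(C)(C)C)C[C@@H](O[Si](C)(C)C(C)(C)C)CCCB1C2CCCC1CCC2 | intermediate
51 | (5S,6R,8R,12S,14S,16S,20R,24S,28S)-8,12,14,16,20,24,28-heptakis[(tert-butyldimethylsilyl)oxy]-5-methylhentriacont-29-yn-6-yl (2Z,7S,9R)-7,9-bis[(tert-butyldimethylsilyl)oxy]-3-methyltridec-2-en-11-ynoate | CCCC[C@H](C)[C@H](OC(=O)/C=C(C)\CCC[C@H](O[Si](C)(C)C(C)(C)C)C[C@H](O[Si](C)(C)C(C)(C)C)CC#CC)C[C@H](O[Si](C)(C)C(C)(C)C)CCC[C@H](O[Si](C)(C)C(C)(C)C)C[C@@H](O[Si](C)(C)C(C)(C)C)C[C@@H](O[Si](C)(C)C(C)(C)C)CCC[C@H](O[Si](C)(C)C(C)(C)C)CCC[C@H](O[Si](C)(C)C(C)(C)C)CCC[C@H](O[Si](C)(C)C(C)(C)C)C#CC | intermediate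
52 | (3Z,8S,10R,14S,18S,22R,26S,28S,30S,34R,36R)-8,10,14,18,22,26,28,30,34-nonakis[(tert-butyldimethylsilyl)oxy]-36-[(2S)-hexan-2-yl]-4-methyl-1-oxacyclohexatriacont-3-en-12-yn-2-one | CCCC[C@H](C)[C@H]1C[C@H](O[Si](C)(C)C(C)(C)C)CCC[C@H](O[Si](C)(C)C(C)(C)C)C[C@@H](O[Si](C)(C)C(C)(C)C)C[C@@H](O[Si](C)(C)C(C)(C)C)CCC[C@H](O[Si](C)(C)C(C)(C)C)CCC[C@H](O[Si](C)(C)C(C)(C)C)CCC[C@H](O[Si](C)(C)C(C)(C)C)C#CC[C@@H](O[Si](C)(C)C(C)(C)C)C[C@@H](O[Si](C)(C)C(C)(C)C)CCC/C(C)=C\C(=O)O1 | intermediate
53 | (3Z,8S,10R,14S,18R,22R,26S,28S,30S,34R,36R)-8,10,14,18,22,26,28,30,34-nonakis[(tert-butyldimethylsilyl)oxy]-36-[(2S)-hexan-2-yl]-4-methyl-1-oxacyclohexatriacont-3-en-2-one | CCCC[C@H](C)[C@H]1C[C@H](O[Si](C)(C)C(C)(C)C)CCC[C@H](O[Si](C)(C)C(C)(C)C)C[C@@H](O[Si](C)(C)C(C)(C)C)C[C@@H](O[Si](C)(C)C(C)(C)C)CCC[C@H](O[Si](C)(C)C(C)(C)C)CCC[C@H](O[Si](C)(C)C(C)(C)C)CCC[C@H](O[Si](C)(C)C(C)(C)C)CCC[C@@H](O[Si](C)(C)C(C)(C)C)C[C@@H](O[Si](C)(C)C(C)(C)C)CCC/C(C)=C\C(=O)O1 | intermediate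
54 | (3Z,8S,10R,14S,18R,22R,26S,28S,30S,34R,36R)-36-[(2S)-hexan-2-yl]-8,10,14,18,22,26,28,30,34-nonahydroxy-4-methyl-1-oxacyclohexatriacont-3-en-2-one (CNP0126363.4) | CCCC[C@H](C)[C@H]1C[C@H](O)CCC[C@H](O)C[C@@H](O)C[C@@H](O)CCC[C@H](O)CCC[C@H](O)CCC[C@H](O)CCC[C@@H](O)C[C@@H](O)CCC/C(C)=C\C(=O)O1 | target

**Step count and risks**

Total: 37 steps. Longest linear sequence: 21 steps (steps 1–7, 9–11, 21–26, 28, 34–37).

Steps least certain to work:

Step 35 (key step). The most likely failure is loss of the ring closure to acyclic diyne oligomerisation, or slow turnover at the C12 alkyne, which is shielded by the propargylic silyl ether, so that the catalyst decomposes before the very dilute substrate is consumed. The fallback sets out from 41 and 49 and returns at 52: the alkyne metathesis is run intermolecularly and the ring is closed by a Pd(dppf)Cl2-catalysed coupling. Compound 41 and an excess of 49, with Mo(≡CC6H4-4-OMe)(OSiPh3)3 at ordinary concentration, should give the open-chain C4–C40 enyne iodoenoate F1 (C11≡C12 formed by cross-metathesis; the homodimer of 49 can re-enter the equilibrium). Hydroboration of the terminal alkene of F1 with 9-BBN to the alkylborane F2, then intramolecular B-alkyl Suzuki–Miyaura coupling under high dilution [Pd(dppf)Cl2, AsPh3, Cs2CO3, DMF/THF/H2O], would close the ring at C3–C4 and give 52.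

Step 4 (step 6 repeats the reaction and shares the risk). The most likely failure is loss of chemoselectivity between epoxide and primary bromide (copper-mediated coupling or halogen–magnesium exchange at C–Br); sluggish magnesium insertion into the chloride 5 is a second possibility. The fallback sets out from 5 (through 7) and returns at 9: the leaving group is introduced only after the C–C bond is made. The Grignard reagent 7 would open the halide-free epoxide (2S)-2-{2-[(4-methoxybenzyl)oxy]ethyl}oxirane F3 (CuI, THF, −30 °C) to the alcohol F4; silylation (TBSOTf, 2,6-lutidine) would give the bis-silyl ether F5; DDQ would free the primary alcohol F6; and bromination with CBr4/PPh3 would give 9.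

Step 28. The most likely failure is erosion of the Z geometry, or addition–elimination at the β-iodo position, when the activated acid meets pyridine and DMAP over the long reaction time a hindered alcohol needs. The fallback sets out from 37 and returns at 51 without ever activating a geometrically labile acid. Acetoacetylation of 37 with 2,2,6-trimethyl-4H-1,3-dioxin-4-one (toluene, 110 °C, via acetylketene) should give the β-keto ester F7. Z-selective enol triflation through the chelated lithium enolate (Tf2O, aqueous LiOH, toluene, 5 °C) should give the (Z)-enol triflate F8. B-alkyl Suzuki–Miyaura coupling of F8 with the borane 50 under the conditions of step 34 would then give 51.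

Step 36. The most likely failure is stalling at the cis-alkene at the hindered propargylic site, with slow attack on the enoate if the conditions are then forced. The fallback sets out from 52 and returns at 53 in two separately controllable stages. Semi-hydrogenation over Pd on CaCO3 poisoned with Pb(OAc)2 and quinoline (H2, 1 bar, EtOAc) should give the (11Z)-cycloalkene F9. Diimide, generated from 2-nitrobenzenesulfonyl hydrazide and Et3N in CH2Cl2, reduces cis-disubstituted alkenes but not trisubstituted conjugated ones and should give 53.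

**Further compounds**

F1 | step 35 | open-chain C4–C40 enyne: 41 extended at C12 by the C4–C11 unit of 49 (C11≡C12, terminal C4=C5 alkene, TBS ethers at O7, O9, O13, O17, O21, O25, O27, O29, O33, O35 (2Z)-3-iodobut-2-enoate) | CCCC[C@H](C)[C@H](OC(=O)/C=C(C)\I)C[C@H](O[Si](C)(C)C(C)(C)C)CCC[C@H](O[Si](C)(C)C(C)(C)C)C[C@@H](O[Si](C)(C)C(C)(C)C)C[C@@H](O[Si](C)(C)C(C)(C)C)CCC[C@H](O[Si](C)(C)C(C)(C)C)CCC[C@H](O[Si](C)(C)C(C)(C)C)CCC[C@H](O[Si](C)(C)C(C)(C)C)C#CC[C@@H](O[Si](C)(C)C(C)(C)C)C[C@@H](O[Si](C)(C)C(C)(C)C)CC=C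
F2 | step 35 | C4-(9-borabicyclo[3.3.1]nonan-9-yl) adduct of F1 | CCCC[C@H](C)[C@H](OC(=O)/C=C(C)\I)C[C@H](O[Si](C)(C)C(C)(C)C)CCC[C@H](O[Si](C)(C)C(C)(C)C)C[C@@H](O[Si](C)(C)C(C)(C)C)C[C@@H](O[Si](C)(C)C(C)(C)C)CCC[C@H](O[Si](C)(C)C(C)(C)C)CCC[C@H](O[Si](C)(C)C(C)(C)C)CCC[C@H](O[Si](C)(C)C(C)(C)C)C#CC[C@@H](O[Si](C)(C)C(C)(C)C)C[C@@H](O[Si](C)(C)C(C)(C)C)CCCB1C2CCCC1CCC2
F3 | step 4 | (2S)-2-{2-[(4-methoxyphenyl)methoxy]ethyl}oxirane | COc1ccc(COCC[C@H]2CO2)cc1
F4 | step 4 | (3R,7S)-7-[(tert-butyldimethylsilyl)oxy]-1-[(4-methoxyphenyl)methoxy]dec-8-yn-3-ol | COc1ccc(COCC[C@H](O)CCC[C@H](O[Si](C)(C)C(C)(C)C)C#CC)cc1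
F5 | step 4 | 1-({[(3R,7S)-3,7-bis[(tert-butyldimethylsilyl)oxy]dec-8-yn-1-yl]oxy}methyl)-4-methoxybenzene | COc1ccc(COCC[C@H](O[Si](C)(C)C(C)(C)C)CCC[C@H](O[Si](C)(C)C(C)(C)C)C#CC)cc1
F6 | step 4 | (3R,7S)-3,7-bis[(tert-butyldimethylsilyl)oxy]dec-8-yn-1-ol | OCC[C@H](O[Si](C)(C)C(C)(C)C)CCC[C@H](O[Si](C)(C)C(C)(C)C)C#CC
F7 | step 28 | O35 3-oxobutanoate (acetoacetate) of 37 | CCCC[C@H](C)[C@H](OC(=O)CC(C)=O)C[C@H](O[Si](C)(C)C(C)(C)C)CCC[C@H](O[Si](C)(C)C(C)(C)C)C[C@@H](O[Si](C)(C)C(C)(C)C)C[C@@H](O[Si](C)(C)C(C)(C)C)CCC[C@H](O[Si](C)(C)C(C)(C)C)CCC[C@H](O[Si](C)(C)C(C)(C)C)CCC[C@H](O[Si](C)(C)C(C)(C)C)C#CC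
F8 | step 28 | O35 (2Z)-3-{[(trifluoromethyl)sulfonyl]oxy}but-2-enoate of 37 | CCCC[C@H](C)[C@H](OC(=O)/C=C(C)\OS(=O)(=O)C(F)(F)F)C[C@H](O[Si](C)(C)C(C)(C)C)CCC[C@H](O[Si](C)(C)C(C)(C)C)C[C@@H](O[Si](C)(C)C(C)(C)C)C[C@@H](O[Si](C)(C)C(C)(C)C)CCC[C@H](O[Si](C)(C)C(C)(C)C)CCC[C@H](O[Si](C)(C)C(C)(C)C)CCC[C@H](O[Si](C)(C)C(C)(C)C)C#CC
F9 | step 36 | (3Z,12Z)-nonakis-TBS macrolactone (cis-C11=C12 cycloalkene from 52) | CCCC[C@H](C)[C@H]1C[C@H](O[Si](C)(C)C(C)(C)C)CCC[C@H](O[Si](C)(C)C(C)(C)C)C[C@@H](O[Si](C)(C)C(C)(C)C)C[C@@H](O[Si](C)(C)C(C)(C)C)CCC[C@H](O[Si](C)(C)C(C)(C)C)CCC[C@H](O[Si](C)(C)C(C)(C)C)CCC[C@H](O[Si](C)(C)C(C)(C)C)/C=C\C[C@@H](O[Si](C)(C)C(C)(C)C)C[C@@H](O[Si](C)(C)C(C)(C)C)CCC/C(C)=C\C(=O)O1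
A1 | alternative 1 | pentane-1,5-diol | OCCCCCO
A2 | alternative 1 | (4R,8R)-undeca-1,10-diene-4,8-diol | C=CC[C@H](O)CCC[C@@H](O)CC=C
A3 | alternative 2 | C5–C40 chain with 1,3-dithianes at C15 and C19, free 17-OH, 35-O-triethylsilyl, C5 dioxolane, other carbinols as TBS ethers | CCCC[C@H](C)[C@H](O[Si](CC)(CC)CC)C[C@H](O[Si](C)(C)C(C)(C)C)CCC[C@H](O[Si](C)(C)C(C)(C)C)C[C@@H](O[Si](C)(C)C(C)(C)C)C[C@@H](O[Si](C)(C)C(C)(C)C)CCC[C@H](O[Si](C)(C)C(C)(C)C)CC1(SCCCS1)C[C@H](O)CC1(SCCCS1)C[C@H](O[Si](C)(C)C(C)(C)C)CCC[C@@H](O[Si](C)(C)C(C)(C)C)C[C@@H](O[Si](C)(C)C(C)(C)C)CC1OCCO1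
A4 | alternative 3 | methyl C1–C40 (2Z,23E)-dienoate with free 21,25-anti-diol, 35-OPMB, other carbinols as TBS ethers | CCCC[C@H](C)[C@H](OCc1ccc(OC)cc1)C[C@H](O[Si](C)(C)C(C)(C)C)CCC[C@H](O[Si](C)(C)C(C)(C)C)C[C@@H](O[Si](C)(C)C(C)(C)C)C[C@@H](O)/C=C/C[C@H](O)CCC[C@H](O[Si](C)(C)C(C)(C)C)CCC[C@H](O[Si](C)(C)C(C)(C)C)CCC[C@@H](O[Si](C)(C)C(C)(C)C)C[C@@H](O[Si](C)(C)C(C)(C)C)CCC/C(C)=C\C(=O)OC
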